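## Retrosynthetic overview

1. Locants: ring A is the terminal 2-ethylpyranone and ring B the central pyranone. The chain is C8 [CH(CH3) on ring A]–C9=C10(CH3)–C11(OH)–C12(CH3)–C13(OH)–C14 [CH(CH3) on ring B]; the far arm of ring B is C15 [CH(CH3)]–C16(OH)–Et.
2. Last bond, C8–C9: enantioconvergent Ni-catalysed radical cross-coupling of racemic 1-chloroethyl-pyranone 7 with the unprotected alkenyl bromide triol 24. It sets C8 and joins the two halves.
3. C11–C12: Ipc2B-mediated syn-aldol of ethyl ketone 14 with bromo-enal 18. C13: 1,3-syn reduction.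
4. C13–C14 and C15–C16: two Ni-catalysed radical acylations of pyranonyl-ethyl chlorides with propanoyl chloride, using antipodal ligands for C14 and C15. C16: Felkin reduction.
5. Ring order: pyranone 5 is built once (3-pentanone + 2 propionic acid). One molecule is elaborated on both ethyl arms into ring B; a second, as chloride 7, is attached last as ring A.

Assumption: in steps 9 and 11 the ligand or reagent antipode written is the one taken, by analogy with 1-arylethyl chlorides and simple ethyl ketones, to give the configuration drawn; if the sense of induction proves opposite, the antipode is used and nothing else changes.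

## Route

Step 1
Reactants: 1 3-pentanone; 2 propionic acid
Product: 5 2,6-diethyl-3,5-dimethyl-4H-pyran-4-one, via 4-methylheptane-3,5-dione 3 (not isolated), via 4,6-dimethylnonane-3,5,7-trione 4 (not isolated)
Conditions: EtCO2H (4 equiv), polyphosphoric acid, 120 °C
Reagents that add atoms: propionic acid (second equivalent) CCC(=O)O
Why: PPA pyranone synthesis, in which two molecules of propionic acid are built in: the first C-acylates one alpha carbon of the ketone to give diketone 3, the second acylates the other alpha carbon to give the 3,5,7-trione 4, and 4 cyclodehydrates to the 4-pyranone (three molecules of water lost overall), which has no stereocentre.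

Step 2
Reactants: 5 2,6-diethyl-3,5-dimethyl-4H-pyran-4-one
Product: 7 rac-2-(1-chloroethyl)-6-ethyl-3,5-dimethyl-4H-pyran-4-one, via lithium dienolate 6 (not isolated)
Conditions: LiN(iPr)2 (1.05 equiv), THF, −78 °C; cannulate into C2Cl6 (1.5 equiv), THF, −78 °C
Reagents that add atoms: hexachloroethane ClC(Cl)(Cl)C(Cl)(Cl)Cl
Why: Kinetic deprotonation at the ethyl CH2 gives the vinylogous enolate 6, which is chlorinated at the exocyclic carbon by C2Cl6 (electrophilic halogenation of an extended enolate) with return to the pyranone; inverse addition limits proton exchange and dichlorination, and the centre is left racemic because steps 3 and 11 are stereoconvergent.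

Step 3
Reactants: 7 rac-2-(1-chloroethyl)-6-ethyl-3,5-dimethyl-4H-pyran-4-one; 8 propanoyl chloride
Product: 9 2-ethyl-3,5-dimethyl-6-[(2S)-3-oxopentan-2-yl]-4H-pyran-4-one
Conditions: 7 (1.5 equiv), NiCl2(dme) (10 mol %), Ph-BOX (22 mol %, enantiomer giving the (S)-ketone), Mn powder (3 equiv), 2,6-dimethylbenzoic acid (0.75 equiv), 3 Å MS, DMA/THF 3:7, 20 °C
Reagents that add atoms: none
Why: Enantioconvergent Ni-catalysed reductive acyl cross-coupling of a secondary benzylic-type chloride with an acid chloride: chlorine-atom abstraction gives the planar pyranone-stabilised radical, which the chiral acyl–nickel complex captures so that both enantiomers of 7 give the (S)-ketone centre (C15), and the new C–H, held in the ring plane by allylic strain with the adjacent ring methyl, does not racemise under the buffered conditions.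

Step 4
Reactants: 9 2-ethyl-3,5-dimethyl-6-[(2S)-3-oxopentan-2-yl]-4H-pyran-4-one
Product: 11 2-ethyl-3,5-dimethyl-6-[(2R,3R)-3-(triethylsilyloxy)pentan-2-yl]-4H-pyran-4-one, via lithium alkoxide 10 (not isolated)
Conditions: LiBH(s-Bu)3 (1.1 equiv), THF, −78 °C; then TESOTf (1.3 equiv), 2,6-lutidine, −78 → 0 °C
Reagents that add atoms: triethylsilyl trifluoromethanesulfonate CC[Si](CC)(CC)OS(=O)(=O)C(F)(F)F
Why: Felkin–Anh reduction: the bulky hydride attacks the ketone anti to the pyranone (large group) to give the anti (2R,3R) carbinol (C16), chemoselectively over the vinylogous-ester ring carbonyl, and the alkoxide is silylated cold in the same flask before retro-aldol cleavage can occur.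

Step 5
Reactants: 11 2-ethyl-3,5-dimethyl-6-[(2R,3R)-3-(triethylsilyloxy)pentan-2-yl]-4H-pyran-4-one
Product: 13 2-(1-chloroethyl)-3,5-dimethyl-6-[(2R,3R)-3-(triethylsilyloxy)pentan-2-yl]-4H-pyran-4-one (1:1 epimers at CHCl), via lithium dienolate 12 (not isolated)
Conditions: LiN(iPr)2 (1.1 equiv), THF, −78 °C; cannulate into C2Cl6 (1.5 equiv), THF, −78 °C
Reagents that add atoms: hexachloroethane ClC(Cl)(Cl)C(Cl)(Cl)Cl
Why: Same vinylogous enolate chlorination as step 2, now at the only unhindered ring-bound CH2 (the other arm has a hindered tertiary C–H); the epimer mixture at CHCl is irrelevant because step 6 is stereoconvergent.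

Step 6
Reactants: 13 2-(1-chloroethyl)-3,5-dimethyl-6-[(2R,3R)-3-(triethylsilyloxy)pentan-2-yl]-4H-pyran-4-one; 8 propanoyl chloride
Product: 14 3,5-dimethyl-2-[(2R)-3-oxopentan-2-yl]-6-[(2R,3R)-3-(triethylsilyloxy)pentan-2-yl]-4H-pyran-4-one
Conditions: EtCOCl (2 equiv), NiCl2(dme) (10 mol %), Ph-BOX (22 mol %, enantiomer giving the drawn configuration at C14), Mn powder (3 equiv), 2,6-dimethylbenzoic acid (0.75 equiv), 3 Å MS, DMA/THF 3:7, 20 °C
Reagents that add atoms: none
Why: Same enantioconvergent radical acyl cross-coupling with the ligand antipodal to that of step 3: catalyst control (the existing centres are remote) sets C14 as the (R)-ketone centre, the local mirror image of C15, and chromatographic removal of the minor diastereomer also raises the enantiomeric purity carried forward.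

Step 7
Reactants: 15 prop-2-yn-1-ol
Product: 17 (E)-3-bromo-2-methylprop-2-en-1-ol, via alkenylalane 16 (not isolated)
Conditions: AlMe3 (3 equiv), Cp2ZrCl2 (0.25 equiv), CH2Cl2, 0 °C → rt; then NBS, THF, −30 °C; aqueous work-up
Reagents that add atoms: trimethylaluminium C[Al](C)C; N-bromosuccinimide O=C1CCC(=O)N1Br
Why: Negishi zirconium-catalysed carboalumination adds CH3 and Al syn across the alkyne with Al on the terminal carbon, and bromodealumination with retention gives only the E alkenyl bromide.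

Step 8
Reactants: 17 (E)-3-bromo-2-methylprop-2-en-1-ol
Product: 18 (E)-3-bromo-2-methylprop-2-enal
Conditions: MnO2 (10 equiv), CH2Cl2, rt
Reagents that add atoms: none
Why: Allylic alcohol oxidation with MnO2 gives the enal without touching the alkenyl bromide or its geometry.

Step 9
Reactants: 14 3,5-dimethyl-2-[(2R)-3-oxopentan-2-yl]-6-[(2R,3R)-3-(triethylsilyloxy)pentan-2-yl]-4H-pyran-4-one; 18 (E)-3-bromo-2-methylprop-2-enal
Product: 21 2-[(2R,4R,5R,6E)-7-bromo-5-hydroxy-4,6-dimethyl-3-oxohept-6-en-2-yl]-3,5-dimethyl-6-[(2R,3R)-3-(triethylsilyloxy)pentan-2-yl]-4H-pyran-4-one, via boron enolate 19 (not isolated), via boron aldolate 20 (not isolated)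
Conditions: (+)-Ipc2BOTf (1.5 equiv), iPr2NEt (2 equiv), CH2Cl2, −78 °C; then 18, −78 → −20 °C; H2O2, MeOH, pH 7 buffer, 0 °C
Reagents that add atoms: none
Why: Paterson boron aldol: the bulky borinyl triflate and amine enolise only the unhindered CH2 (the C14–H is tertiary and lies in the ring plane) to give Z-enolate 19, whose chair Zimmerman–Traxler transition state gives the syn aldol while the Ipc ligands select the enolate face, setting C12 and C11 as (4R,5R) of the heptenyl chain.

Step 10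
Reactants: 21 2-[(2R,4R,5R,6E)-7-bromo-5-hydroxy-4,6-dimethyl-3-oxohept-6-en-2-yl]-3,5-dimethyl-6-[(2R,3R)-3-(triethylsilyloxy)pentan-2-yl]-4H-pyran-4-one
Product: 24 2-[(2S,3S,4S,5R,6E)-7-bromo-3,5-dihydroxy-4,6-dimethylhept-6-en-2-yl]-6-[(2R,3R)-3-hydroxypentan-2-yl]-3,5-dimethyl-4H-pyran-4-one, via diethylboron chelate 22 (not isolated), via silyl-protected diol 23 (not isolated)
Conditions: Et2BOMe (1.2 equiv), THF/MeOH 4:1, −78 °C; NaBH4; AcOH, MeOH co-evaporation; then PPTS, MeOH, rt
Reagents that add atoms: none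
Why: Narasaka–Prasad reduction: hydride adds axially to the six-membered boron chelate 22 to give the 1,3-syn diol (C13), reinforced by Felkin control from C14, and mild acidic methanolysis then removes boron and the TES group in the same operation.

Step 11
Reactants: 24 2-[(2S,3S,4S,5R,6E)-7-bromo-3,5-dihydroxy-4,6-dimethylhept-6-en-2-yl]-6-[(2R,3R)-3-hydroxypentan-2-yl]-3,5-dimethyl-4H-pyran-4-one; 7 rac-2-(1-chloroethyl)-6-ethyl-3,5-dimethyl-4H-pyran-4-one
Product: 25 CNP0328559.3, 2-ethyl-6-[(2S,3E,5R,6S,7S,8S)-5,7-dihydroxy-8-{6-[(2R,3R)-3-hydroxypentan-2-yl]-3,5-dimethyl-4-oxo-4H-pyran-2-yl}-4,6-dimethylnon-3-en-2-yl]-3,5-dimethyl-4H-pyran-4-one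
Conditions: 7 (2 equiv), NiCl2(dme) (10 mol %), (3aR,3a'R,8aS,8a'S)-2,2'-(cyclopropane-1,1-diyl)bis(3a,8a-dihydro-8H-indeno[1,2-d]oxazole) (11 mol %), Mn powder (3 equiv), NaI (0.5 equiv), DMA, 0 °C
Reagents that add atoms: none
Why: Proposed new method: the closest known reaction is the Ni-catalysed enantioconvergent reductive cross-coupling of racemic 1-arylethyl chlorides with alkenyl bromides (chiral bis(oxazoline), Mn); here low-valent nickel inserts into the C–Br bond of 24 with retention of the E geometry, chlorine-atom abstraction from either enantiomer of 7 gives the planar pyranone-stabilised secondary radical, and its capture by the chiral alkenyl–nickel complex followed by reductive elimination forms C8–C9 and sets C8 as S under ligand control, the untested elements being the pyranone in place of an arene, the methyl cis to nickel on the alkenyl partner and the three free hydroxyls, which the neutral Mn/DMA medium should leave untouched.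

## Compound list

1 | 3-pentanone | CCC(=O)CC | starting material
2 | propionic acid | CCC(=O)O | starting material
3 | 4-methylheptane-3,5-dione | CCC(=O)C(C)C(=O)CC | intermediate (not isolated)
4 | 4,6-dimethylnonane-3,5,7-trione | CCC(=O)C(C)C(=O)C(C)C(=O)CC | intermediate (not isolated)
5 | 2,6-diethyl-3,5-dimethyl-4H-pyran-4-one | CCc1oc(CC)c(C)c(=O)c1C | intermediate
6 | lithium 6-ethyl-2-ethylidene-3,5-dimethyl-2H-pyran-4-olate (vinylogous enolate of 5) | [Li+].CC=C1OC(CC)=C(C)C([O-])=C1C | intermediate (not isolated)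
7 | rac-2-(1-chloroethyl)-6-ethyl-3,5-dimethyl-4H-pyran-4-one | CCc1oc(C(C)Cl)c(C)c(=O)c1C | intermediate
8 | propanoyl chloride | CCC(Cl)=O | starting material
9 | 2-ethyl-3,5-dimethyl-6-[(2S)-3-oxopentan-2-yl]-4H-pyran-4-one | CCc1oc([C@H](C)C(=O)CC)c(C)c(=O)c1C | intermediate
10 | lithium (2R,3R)-2-(6-ethyl-3,5-dimethyl-4-oxo-4H-pyran-2-yl)pentan-3-olate | [Li+].CCc1oc([C@H](C)[C@H]([O-])CC)c(C)c(=O)c1C | intermediate (not isolated)
11 | 2-ethyl-3,5-dimethyl-6-[(2R,3R)-3-(triethylsilyloxy)pentan-2-yl]-4H-pyran-4-one | CCc1oc([C@H](C)[C@H](O[Si](CC)(CC)CC)CC)c(C)c(=O)c1C | intermediate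
12 | lithium 2-ethylidene-3,5-dimethyl-6-[(2R,3R)-3-(triethylsilyloxy)pentan-2-yl]-2H-pyran-4-olate (vinylogous enolate of 11) | [Li+].CC=C1OC([C@H](C)[C@H](O[Si](CC)(CC)CC)CC)=C(C)C([O-])=C1C | intermediate (not isolated)
13 | 2-(1-chloroethyl)-3,5-dimethyl-6-[(2R,3R)-3-(triethylsilyloxy)pentan-2-yl]-4H-pyran-4-one, both epimers at CHCl | CC(Cl)c1oc([C@H](C)[C@H](O[Si](CC)(CC)CC)CC)c(C)c(=O)c1C | intermediate
14 | 3,5-dimethyl-2-[(2R)-3-oxopentan-2-yl]-6-[(2R,3R)-3-(triethylsilyloxy)pentan-2-yl]-4H-pyran-4-one | CCC(=O)[C@H](C)c1oc([C@H](C)[C@H](O[Si](CC)(CC)CC)CC)c(C)c(=O)c1C | intermediate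
15 | prop-2-yn-1-ol | C#CCO | starting material
16 | dimethylaluminium (E)-3-(dimethylalumanyl)-2-methylprop-2-en-1-olate | C[Al](C)/C=C(\C)CO[Al](C)C | intermediate (not isolated)
17 | (E)-3-bromo-2-methylprop-2-en-1-ol | Br/C=C(\C)CO | intermediate
18 | (E)-3-bromo-2-methylprop-2-enal | Br/C=C(\C)C=O | intermediate
19 | (Z)-enol bis(isopinocampheyl)borinate of 14, Ipc from (−)-α-pinene, configuration of 14 retained | C/C=C(\OB([C@H]1C[C@H]2C[C@@H]([C@@H]1C)C2(C)C)[C@H]1C[C@H]2C[C@@H]([C@@H]1C)C2(C)C)[C@H](C)c1oc([C@H](C)[C@H](O[Si](CC)(CC)CC)CC)c(C)c(=O)c1C | intermediate (not isolated)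
20 | O-bis(isopinocampheyl)boryl aldolate of 21 | Br/C=C(\C)[C@H](OB([C@H]1C[C@H]2C[C@@H]([C@@H]1C)C2(C)C)[C@H]1C[C@H]2C[C@@H]([C@@H]1C)C2(C)C)[C@@H](C)C(=O)[C@H](C)c1oc([C@H](C)[C@H](O[Si](CC)(CC)CC)CC)c(C)c(=O)c1C | intermediate (not isolated)
21 | 2-[(2R,4R,5R,6E)-7-bromo-5-hydroxy-4,6-dimethyl-3-oxohept-6-en-2-yl]-3,5-dimethyl-6-[(2R,3R)-3-(triethylsilyloxy)pentan-2-yl]-4H-pyran-4-one | Br/C=C(\C)[C@H](O)[C@@H](C)C(=O)[C@H](C)c1oc([C@H](C)[C@H](O[Si](CC)(CC)CC)CC)c(C)c(=O)c1C | intermediate
22 | O-diethylboryl derivative of 21, boron chelated by the ketone | Br/C=C(\C)[C@H](OB(CC)CC)[C@@H](C)C(=O)[C@H](C)c1oc([C@H](C)[C@H](O[Si](CC)(CC)CC)CC)c(C)c(=O)c1C | intermediate (not isolated)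
23 | 2-[(2S,3S,4S,5R,6E)-7-bromo-3,5-dihydroxy-4,6-dimethylhept-6-en-2-yl]-3,5-dimethyl-6-[(2R,3R)-3-(triethylsilyloxy)pentan-2-yl]-4H-pyran-4-one | Br/C=C(\C)[C@H](O)[C@@H](C)[C@H](O)[C@H](C)c1oc([C@H](C)[C@H](O[Si](CC)(CC)CC)CC)c(C)c(=O)c1C | intermediate (not isolated)
24 | 2-[(2S,3S,4S,5R,6E)-7-bromo-3,5-dihydroxy-4,6-dimethylhept-6-en-2-yl]-6-[(2R,3R)-3-hydroxypentan-2-yl]-3,5-dimethyl-4H-pyran-4-one | Br/C=C(\C)[C@H](O)[C@@H](C)[C@H](O)[C@H](C)c1oc([C@H](C)[C@H](O)CC)c(C)c(=O)c1C | intermediate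
25 | CNP0328559.3, 2-ethyl-6-[(2S,3E,5R,6S,7S,8S)-5,7-dihydroxy-8-{6-[(2R,3R)-3-hydroxypentan-2-yl]-3,5-dimethyl-4-oxo-4H-pyran-2-yl}-4,6-dimethylnon-3-en-2-yl]-3,5-dimethyl-4H-pyran-4-one | CCc1oc([C@@H](C)/C=C(\C)[C@H](O)[C@@H](C)[C@H](O)[C@H](C)c2oc([C@H](C)[C@H](O)CC)c(C)c(=O)c2C)c(C)c(=O)c1C | target

## Step count and risks

Total step count: 11. Longest linear sequence: 9 steps (steps 1, 2, 3, 4, 5, 6, 9, 10, 11); the enal branch (steps 7 and 8) joins at step 9, and chloride 7 is used again at step 11.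

Steps most likely to fail:

**Step 11.** The alkenyl bromide is hindered (methyl cis to nickel) and carries three free hydroxyls, and 7 can homocouple. The fallback moves the radical coupling onto simple partners and makes the aldol the fragment union; it sets out from 7 and 17 and comes back at 25. Chloride 7 and bromo-alcohol 17 are coupled under the step 11 conditions to give (2E,4S)-4-(6-ethyl-3,5-dimethyl-4-oxo-4H-pyran-2-yl)-2-methylpent-2-en-1-ol F1. MnO2 oxidation gives (2E,4S)-4-(6-ethyl-3,5-dimethyl-4-oxo-4H-pyran-2-yl)-2-methylpent-2-enal F2. Boron enolate 19, made from 14 as in step 9, adds to F2 to give the O-bis(isopinocampheyl)boryl aldolate F3, and oxidative work-up gives the syn-aldol adduct 2-ethyl-3,5-dimethyl-6-[(2S,3E,5R,6R,8R)-5-hydroxy-4,6-dimethyl-7-oxo-8-{3,5-dimethyl-4-oxo-6-[(2R,3R)-3-(triethylsilyloxy)pentan-2-yl]-4H-pyran-2-yl}non-3-en-2-yl]-4H-pyran-4-one F4. Et2BOMe converts F4 into its O-diethylboryl chelate F5, NaBH4 reduces this to the triethylsilyl ether of 25 at the pentan-3-ol oxygen F6, and PPTS in MeOH releases 25.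

**Step 9.** Enolisation could go towards the acidic C14–H (wrong regiochemistry or epimerisation), and the enolate face selectivity rests on reagent control. The fallback generates the same enolate without any deprotonation; it sets out from 13 and comes back at 19. Chloride 13 is coupled with acryloyl chloride under the step 6 conditions to give the vinyl ketone 3,5-dimethyl-2-[(2R)-3-oxopent-4-en-2-yl]-6-[(2R,3R)-3-(triethylsilyloxy)pentan-2-yl]-4H-pyran-4-one F7. 1,4-Hydroboration of the s-cis enone with (+)-Ipc2BH in THF at 0 °C gives Z-enolate 19 regiospecifically under neutral conditions, and 19 then reacts with 18 as in the second half of step 9.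

**Step 6 (step 3 shares the risk on a simpler substrate).** The acyl cross-coupling on the elaborated chloride may give low selectivity or mainly reduction and homocoupling. The fallback replaces the catalytic radical acylation by a polar acylation with epimer recycling; it sets out from 11 and comes back at 14. Dienolate 12, made from 11 as in step 5, is added to N-methoxy-N-methylpropanamide at −78 °C to give the tetrahedral lithium N-methoxy-N-methyl hemiaminal adduct F8, which is stable to proton exchange. Aqueous work-up gives 14 together with its epimer 3,5-dimethyl-2-[(2S)-3-oxopentan-2-yl]-6-[(2R,3R)-3-(triethylsilyloxy)pentan-2-yl]-4H-pyran-4-one F9. The two are separated by chromatography, and F9 is re-equilibrated with DBU and recycled to 14.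

## Further compounds

F1 | step 11 | (2E,4S)-4-(6-ethyl-3,5-dimethyl-4-oxo-4H-pyran-2-yl)-2-methylpent-2-en-1-ol | CCc1oc([C@@H](C)/C=C(\C)CO)c(C)c(=O)c1C
F2 | step 11 | (2E,4S)-4-(6-ethyl-3,5-dimethyl-4-oxo-4H-pyran-2-yl)-2-methylpent-2-enal | CCc1oc([C@@H](C)/C=C(\C)C=O)c(C)c(=O)c1C
F3 | step 11 | O-bis(isopinocampheyl)boryl aldolate of F4 | CCc1oc([C@@H](C)/C=C(\C)[C@H](OB([C@H]2C[C@H]3C[C@@H]([C@@H]2C)C3(C)C)[C@H]2C[C@H]3C[C@@H]([C@@H]2C)C3(C)C)[C@@H](C)C(=O)[C@H](C)c2oc([C@H](C)[C@H](O[Si](CC)(CC)CC)CC)c(C)c(=O)c2C)c(C)c(=O)c1C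
F4 | step 11 | 2-ethyl-3,5-dimethyl-6-[(2S,3E,5R,6R,8R)-5-hydroxy-4,6-dimethyl-7-oxo-8-{3,5-dimethyl-4-oxo-6-[(2R,3R)-3-(triethylsilyloxy)pentan-2-yl]-4H-pyran-2-yl}non-3-en-2-yl]-4H-pyran-4-one | CCc1oc([C@@H](C)/C=C(\C)[C@H](O)[C@@H](C)C(=O)[C@H](C)c2oc([C@H](C)[C@H](O[Si](CC)(CC)CC)CC)c(C)c(=O)c2C)c(C)c(=O)c1C
F5 | step 11 | O-diethylboryl chelate of F4 | CCc1oc([C@@H](C)/C=C(\C)[C@H](OB(CC)CC)[C@@H](C)C(=O)[C@H](C)c2oc([C@H](C)[C@H](O[Si](CC)(CC)CC)CC)c(C)c(=O)c2C)c(C)c(=O)c1C
F6 | step 11 | triethylsilyl ether of 25 at the pentan-3-ol oxygen | CCc1oc([C@@H](C)/C=C(\C)[C@H](O)[C@@H](C)[C@H](O)[C@H](C)c2oc([C@H](C)[C@H](O[Si](CC)(CC)CC)CC)c(C)c(=O)c2C)c(C)c(=O)c1C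
F7 | step 9 | 3,5-dimethyl-2-[(2R)-3-oxopent-4-en-2-yl]-6-[(2R,3R)-3-(triethylsilyloxy)pentan-2-yl]-4H-pyran-4-one | C=CC(=O)[C@H](C)c1oc([C@H](C)[C@H](O[Si](CC)(CC)CC)CC)c(C)c(=O)c1C
F8 | step 6 | tetrahedral lithium N-methoxy-N-methyl hemiaminal adduct of 12 and N-methoxy-N-methylpropanamide | [Li+].CCC([O-])(N(C)OC)C(C)c1oc([C@H](C)[C@H](O[Si](CC)(CC)CC)CC)c(C)c(=O)c1C
F9 | step 6 | 3,5-dimethyl-2-[(2S)-3-oxopentan-2-yl]-6-[(2R,3R)-3-(triethylsilyloxy)pentan-2-yl]-4H-pyran-4-one | CCC(=O)[C@@H](C)c1oc([C@H](C)[C@H](O[Si](CC)(CC)CC)CC)c(C)c(=O)c1C
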